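**Strategy.** Ring C, the pyranone O1–C2=C3–C4(=O)–C4a–C8a, is cut into three pieces: an ortho-iodophenol of ring A (C4a–I beside C8a–OH), carbon monoxide (C4) and the ring B arylacetylene (C3, C2). One palladium-catalysed carbonylative alkynylation–cyclisation forms C4a–C4, C4–C3 and O1–C2 and closes ring C. Its substrate is an enantiopure iodoresorcinol: a 5-benzyloxyresorcinol carrying the (R)-1-arylethyl arm between its two hydroxyls, with iodine between the benzyl ether and one hydroxyl, so only the 8-substituted flavone can form. The stereocentre comes from a hydroxyl-directed asymmetric hydrogenation of a 1,1-diarylethene. C3 hydroxylation and global debenzylation finish the synthesis.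

Key step: step 9

Remark: the sense of induction in the directed hydrogenation (step 6) cannot be predicted with confidence for a 2,6-dihydroxyaryl alkene; both ligand antipodes are available, and the one giving the R product is to be fixed in a pilot run (anomalous-dispersion X-ray analysis of the iodide made in step 7).

Step 1
Reactants: 1 phloroglucinol
Product: 2 5-(benzyloxy)benzene-1,3-diol
Conditions: 1 (2.5 equiv), BnBr (1 equiv), K2CO3, DMF, 0 °C to rt; excess 1 removed by aqueous wash
Reagents that add atoms: benzyl bromide, BrCc1ccccc1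
Why: Williamson ether synthesis; with the triol in excess, mono-O-benzylation should be the main alkylation event, and the polar unreacted triol is separated by extraction.

Step 2
Reactants: 2 5-(benzyloxy)benzene-1,3-diol
Product: 3 1-(benzyloxy)-3,5-bis(methoxymethoxy)benzene
Conditions: MOMCl (2.6 equiv), iPr2NEt (3 equiv), CH2Cl2, 0 °C to rt
Reagents that add atoms: chloromethyl methyl ether, COCCl
Why: Base-mediated O-alkylation (acetal protection) of both phenols installs the two MOM ethers that later direct lithiation to the carbon between them.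

Step 3
Reactants: 4 acetosyringone
Product: 5 1-[4-(benzyloxy)-3,5-dimethoxyphenyl]ethan-1-one
Conditions: BnBr (1.2 equiv), K2CO3, DMF, 60 °C
Reagents that add atoms: benzyl bromide, BrCc1ccccc1
Why: Williamson etherification masks the only acidic O–H of the ketone partner before the organometallic addition.

Step 4
Reactants: 3 1-(benzyloxy)-3,5-bis(methoxymethoxy)benzene, 5 1-[4-(benzyloxy)-3,5-dimethoxyphenyl]ethan-1-one
Product: 8 rac-1-[4-(benzyloxy)-2,6-bis(methoxymethoxy)phenyl]-1-[4-(benzyloxy)-3,5-dimethoxyphenyl]ethan-1-ol, via aryllithium 6 (not isolated), via arylcerium dichloride 7 (not isolated)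
Conditions: n-BuLi (1.1 equiv), THF, 0 °C, 1 h; CeCl3 (anhydrous, 1.2 equiv), −78 °C; then 5, −78 to 0 °C; aq. NH4Cl
Reagents that add atoms: none
Why: Directed ortho-metalation removes the C–H flanked by two OMOM groups (the most acidic and best-coordinated site, preferred over the positions next to the benzyl ether), and transmetalation to the less basic organocerium favours 1,2-addition to the enolisable aryl methyl ketone over proton transfer; the racemic carbinol centre is destroyed in step 5.

Step 5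
Reactants: 8 rac-1-[4-(benzyloxy)-2,6-bis(methoxymethoxy)phenyl]-1-[4-(benzyloxy)-3,5-dimethoxyphenyl]ethan-1-ol
Product: 10 5-(benzyloxy)-2-{1-[4-(benzyloxy)-3,5-dimethoxyphenyl]ethenyl}benzene-1,3-diol, via bis-MOM diarylethene 9 (not isolated)
Conditions: conc. HCl (cat.), MeOH–THF (1:1, 0.02 M), 50 °C; NaHCO3 work-up
Reagents that add atoms: none
Why: Acid ionises the doubly benzylic tertiary carbinol (E1 dehydration, cation stabilised by both oxygenated rings) to the 1,1-diarylethene, and the same acid transacetalises both aryl MOM ethers to methanol; the 2,6-disubstituted ring next to the alkene carbon and the high dilution should hold back methanol re-addition and cationic dimerisation.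

Step 6
Reactants: 10 5-(benzyloxy)-2-{1-[4-(benzyloxy)-3,5-dimethoxyphenyl]ethenyl}benzene-1,3-diol
Product: 11 5-(benzyloxy)-2-{(1R)-1-[4-(benzyloxy)-3,5-dimethoxyphenyl]ethyl}benzene-1,3-diol
Conditions: [Rh(nbd)2]BF4 (2 mol%), the Josiphos ligand 1-[2-(diphenylphosphino)ferrocenyl]ethyldi-tert-butylphosphine (2.2 mol%; the antipode that gives the R product), Et3N (10 mol%), H2 (20 bar), MeOH, rt
Reagents that add atoms: none
Why: Rhodium-catalysed hydroxyl-directed asymmetric hydrogenation of a 1-aryl-1-(2-hydroxyaryl)ethene: a phenol ortho to the alkene binds rhodium together with the C=C, so the chiral bisphosphine decides which alkene face receives H2 and sets the benzylic centre as R (the two ortho hydroxyls are interchangeable by ring rotation), while the benzyl ethers are inert to the homogeneous catalyst.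

Step 7
Reactants: 11 5-(benzyloxy)-2-{(1R)-1-[4-(benzyloxy)-3,5-dimethoxyphenyl]ethyl}benzene-1,3-diol
Product: 12 5-(benzyloxy)-2-{(1R)-1-[4-(benzyloxy)-3,5-dimethoxyphenyl]ethyl}-4-iodobenzene-1,3-diol
Conditions: NIS (1.0 equiv), MeCN, −30 °C, dark; used promptly
Reagents that add atoms: N-iodosuccinimide, O=C1CCC(=O)N1I
Why: Electrophilic aromatic iodination: the two free positions of ring A are equivalent and far more activated than the syringyl ring, so one equivalent at low temperature should give a single mono-iodide with iodine between OH and OBn; both hydroxyls are left free because the one next to iodine is the ring-closing nucleophile of step 9 and the two cannot be told apart before iodination.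

Step 8
Reactants: 13 4-(benzyloxy)-3-methoxybenzaldehyde (O-benzylvanillin, commercial)
Product: 14 1-(benzyloxy)-4-ethynyl-2-methoxybenzene
Conditions: dimethyl (1-diazo-2-oxopropyl)phosphonate (1.3 equiv), K2CO3 (2 equiv), MeOH, rt
Reagents that add atoms: dimethyl (1-diazo-2-oxopropyl)phosphonate, CC(=O)C(=[N+]=[N-])P(=O)(OC)OC
Why: Seyferth–Gilbert homologation in the Ohira–Bestmann variant: methanolysis frees the diazomethylphosphonate anion, which olefinates the aldehyde, and loss of N2 with 1,2-hydride shift gives the terminal alkyne under conditions that leave the benzyl ether untouched.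

Step 9
Reactants: 12 5-(benzyloxy)-2-{(1R)-1-[4-(benzyloxy)-3,5-dimethoxyphenyl]ethyl}-4-iodobenzene-1,3-diol, 14 1-(benzyloxy)-4-ethynyl-2-methoxybenzene, 15 carbon monoxide
Product: 18 5-(benzyloxy)-2-[4-(benzyloxy)-3-methoxyphenyl]-8-{(1R)-1-[4-(benzyloxy)-3,5-dimethoxyphenyl]ethyl}-7-hydroxy-4H-chromen-4-one, via hydroxyaryl ynone 16 (not isolated), via diethylamino enone 17 (not isolated)
Conditions: PdCl2(dppf) (5 mol%), CO (20 bar), Et2NH (solvent), 100–120 °C, autoclave
Reagents that add atoms: carbon monoxide, [C-]#[O+] (compound 15)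
Why: Zerovalent palladium, formed in the flask from PdCl2(dppf), inserts into the C–I bond of 12, CO inserts to give the aroyl–palladium species, and amine-assisted coupling with the terminal alkyne 14 (a copper-free carbonylative Sonogashira coupling) releases the ortho-hydroxyaryl ynone 16. Diethylamine then adds to the ynone to give the β-amino enone 17, and the hydroxyl ortho to the new acyl group displaces the amine by conjugate addition–elimination, so ring C closes through the O1–C2 bond in a 6-endo mode (6-endo-dig with respect to 16, 6-endo-trig addition–elimination through 17). The closest known reaction is the palladium-catalysed carbonylative annulation of ortho-iodophenols with terminal arylacetylenes under CO in diethylamine, which gives flavones. No stereocentre is created; no bond to the existing benzylic centre is made or broken and its C–H is far too weakly acidic for the amine, so the R configuration should be carried through. The step needs 6-endo rather than 5-exo (aurone) closure, which the secondary-amine pathway through 17 secures, and the 8- rather than the 6-substituted flavone, which the substrate secures because the only hydroxyl ortho to iodine is the one beside the arylethyl arm while the other ortho position is a benzyl ether. The second phenol is para to the reacting carbon, cannot reach the ynone and should remain as the 7-hydroxyl.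

Step 10
Reactants: 18 5-(benzyloxy)-2-[4-(benzyloxy)-3-methoxyphenyl]-8-{(1R)-1-[4-(benzyloxy)-3,5-dimethoxyphenyl]ethyl}-7-hydroxy-4H-chromen-4-one
Product: 19 5,7-bis(benzyloxy)-2-[4-(benzyloxy)-3-methoxyphenyl]-8-{(1R)-1-[4-(benzyloxy)-3,5-dimethoxyphenyl]ethyl}-4H-chromen-4-one
Conditions: BnBr (1.3 equiv), K2CO3, DMF, rt
Reagents that add atoms: benzyl bromide, BrCc1ccccc1
Why: Williamson benzylation of the acidic 7-hydroxyl (a vinylogous acid) removes the last free phenol before the oxidation step.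

Step 11
Reactants: 19 5,7-bis(benzyloxy)-2-[4-(benzyloxy)-3-methoxyphenyl]-8-{(1R)-1-[4-(benzyloxy)-3,5-dimethoxyphenyl]ethyl}-4H-chromen-4-one
Product: 21 5,7-bis(benzyloxy)-2-[4-(benzyloxy)-3-methoxyphenyl]-8-{(1R)-1-[4-(benzyloxy)-3,5-dimethoxyphenyl]ethyl}-3-hydroxy-4H-chromen-4-one, via flavone epoxide 20 (not isolated)
Conditions: DMDO (acetone solution, 3–4 equiv), CH2Cl2, 0 °C, dark; evaporate; p-TsOH·H2O (cat.), CHCl3, rt
Reagents that add atoms: dimethyldioxirane, CC1(C)OO1
Why: Dioxirane epoxidation of the flavone C2=C3 bond gives the 2,3-epoxide, whose acid-catalysed opening at C2 (oxocarbenium stabilised by O1 and ring B) and loss of the C3 proton give the 3-hydroxyflavone, a flavone-to-flavonol oxidation established on perbenzylated polyoxygenated flavones; the benzylic stereocentre is not involved.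

Step 12
Reactants: 21 5,7-bis(benzyloxy)-2-[4-(benzyloxy)-3-methoxyphenyl]-8-{(1R)-1-[4-(benzyloxy)-3,5-dimethoxyphenyl]ethyl}-3-hydroxy-4H-chromen-4-one
Product: 22 3,5,7-trihydroxy-2-(4-hydroxy-3-methoxyphenyl)-8-[(1R)-1-(4-hydroxy-3,5-dimethoxyphenyl)ethyl]-4H-chromen-4-one (CNP0261887.1)
Conditions: H2 (1 atm), 10% Pd/C, THF–MeOH (1:1), rt
Reagents that add atoms: none
Why: Heterogeneous hydrogenolysis cleaves the four O-benzyl ethers, while the flavonol enone, the aryl methyl ethers and the C–C-bonded stereocentre are inert under one atmosphere of H2.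

**Compound list**

1 | phloroglucinol | Oc1cc(O)cc(O)c1 | starting material
2 | 5-(benzyloxy)benzene-1,3-diol | Oc1cc(O)cc(OCc2ccccc2)c1 | intermediate
3 | 1-(benzyloxy)-3,5-bis(methoxymethoxy)benzene | COCOc1cc(OCOC)cc(OCc2ccccc2)c1 | intermediate
4 | acetosyringone | CC(=O)c1cc(OC)c(O)c(OC)c1 | starting material
5 | 1-[4-(benzyloxy)-3,5-dimethoxyphenyl]ethan-1-one | CC(=O)c1cc(OC)c(OCc2ccccc2)c(OC)c1 | intermediate
6 | [4-(benzyloxy)-2,6-bis(methoxymethoxy)phenyl]lithium | [Li]c1c(OCOC)cc(OCc2ccccc2)cc1OCOC | intermediate (not isolated)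
7 | [4-(benzyloxy)-2,6-bis(methoxymethoxy)phenyl]cerium dichloride | Cl[Ce](Cl)c1c(OCOC)cc(OCc2ccccc2)cc1OCOC | intermediate (not isolated)
8 | rac-1-[4-(benzyloxy)-2,6-bis(methoxymethoxy)phenyl]-1-[4-(benzyloxy)-3,5-dimethoxyphenyl]ethan-1-ol | COCOc1cc(OCc2ccccc2)cc(OCOC)c1C(C)(O)c1cc(OC)c(OCc2ccccc2)c(OC)c1 | intermediate
9 | 5-(benzyloxy)-2-{1-[4-(benzyloxy)-3,5-dimethoxyphenyl]ethenyl}-1,3-bis(methoxymethoxy)benzene | COCOc1cc(OCc2ccccc2)cc(OCOC)c1C(=C)c1cc(OC)c(OCc2ccccc2)c(OC)c1 | intermediate (not isolated)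
10 | 5-(benzyloxy)-2-{1-[4-(benzyloxy)-3,5-dimethoxyphenyl]ethenyl}benzene-1,3-diol | Oc1cc(OCc2ccccc2)cc(O)c1C(=C)c1cc(OC)c(OCc2ccccc2)c(OC)c1 | intermediate
11 | 5-(benzyloxy)-2-{(1R)-1-[4-(benzyloxy)-3,5-dimethoxyphenyl]ethyl}benzene-1,3-diol | Oc1cc(OCc2ccccc2)cc(O)c1[C@H](C)c1cc(OC)c(OCc2ccccc2)c(OC)c1 | intermediate
12 | 5-(benzyloxy)-2-{(1R)-1-[4-(benzyloxy)-3,5-dimethoxyphenyl]ethyl}-4-iodobenzene-1,3-diol | Oc1cc(OCc2ccccc2)c(I)c(O)c1[C@H](C)c1cc(OC)c(OCc2ccccc2)c(OC)c1 | intermediate
13 | 4-(benzyloxy)-3-methoxybenzaldehyde | COc1cc(C=O)ccc1OCc1ccccc1 | starting material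
14 | 1-(benzyloxy)-4-ethynyl-2-methoxybenzene | C#Cc1ccc(OCc2ccccc2)c(OC)c1 | intermediate
15 | carbon monoxide | [C-]#[O+] | starting material
16 | 1-{6-(benzyloxy)-3-[(1R)-1-[4-(benzyloxy)-3,5-dimethoxyphenyl]ethyl]-2,4-dihydroxyphenyl}-3-[4-(benzyloxy)-3-methoxyphenyl]prop-2-yn-1-one | O=C(C#Cc1ccc(OCc2ccccc2)c(OC)c1)c1c(OCc2ccccc2)cc(O)c([C@H](C)c2cc(OC)c(OCc3ccccc3)c(OC)c2)c1O | intermediate (not isolated)
17 | 1-{6-(benzyloxy)-3-[(1R)-1-[4-(benzyloxy)-3,5-dimethoxyphenyl]ethyl]-2,4-dihydroxyphenyl}-3-[4-(benzyloxy)-3-methoxyphenyl]-3-(diethylamino)prop-2-en-1-one (alkene geometry not defined) | CCN(CC)C(=CC(=O)c1c(OCc2ccccc2)cc(O)c([C@H](C)c2cc(OC)c(OCc3ccccc3)c(OC)c2)c1O)c1ccc(OCc2ccccc2)c(OC)c1 | intermediate (not isolated)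
18 | 5-(benzyloxy)-2-[4-(benzyloxy)-3-methoxyphenyl]-8-{(1R)-1-[4-(benzyloxy)-3,5-dimethoxyphenyl]ethyl}-7-hydroxy-4H-chromen-4-one | COc1cc(-c2cc(=O)c3c(OCc4ccccc4)cc(O)c([C@H](C)c4cc(OC)c(OCc5ccccc5)c(OC)c4)c3o2)ccc1OCc1ccccc1 | intermediate
19 | 5,7-bis(benzyloxy)-2-[4-(benzyloxy)-3-methoxyphenyl]-8-{(1R)-1-[4-(benzyloxy)-3,5-dimethoxyphenyl]ethyl}-4H-chromen-4-one | COc1cc(-c2cc(=O)c3c(OCc4ccccc4)cc(OCc4ccccc4)c([C@H](C)c4cc(OC)c(OCc5ccccc5)c(OC)c4)c3o2)ccc1OCc1ccccc1 | intermediate
20 | 2,3-epoxide of 19 (oxirane fused across C2–C3, mixture of epoxide diastereomers, R at the benzylic centre) | COc1cc(C23OC2C(=O)c2c(OCc4ccccc4)cc(OCc4ccccc4)c([C@H](C)c4cc(OC)c(OCc5ccccc5)c(OC)c4)c2O3)ccc1OCc1ccccc1 | intermediate (not isolated)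
21 | 5,7-bis(benzyloxy)-2-[4-(benzyloxy)-3-methoxyphenyl]-8-{(1R)-1-[4-(benzyloxy)-3,5-dimethoxyphenyl]ethyl}-3-hydroxy-4H-chromen-4-one | COc1cc(-c2oc3c([C@H](C)c4cc(OC)c(OCc5ccccc5)c(OC)c4)c(OCc4ccccc4)cc(OCc4ccccc4)c3c(=O)c2O)ccc1OCc1ccccc1 | intermediate
22 | 3,5,7-trihydroxy-2-(4-hydroxy-3-methoxyphenyl)-8-[(1R)-1-(4-hydroxy-3,5-dimethoxyphenyl)ethyl]-4H-chromen-4-one | COc1cc(-c2oc3c([C@H](C)c4cc(OC)c(O)c(OC)c4)c(O)cc(O)c3c(=O)c2O)ccc1O | target

**Step count.** Total: 12 steps. Longest linear sequence: 10 steps (steps 1, 2, 4, 5, 6, 7, 9, 10, 11, 12).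

**Steps most likely to fail**

Step 9. The C–I bond is electron-rich and flanked on both sides, so oxidative addition may be slow. The aroyl–palladium intermediate may be captured by diethylamine (amide formation), or closure may go 5-exo to the aurone. Fallback, from 12 to 19 without carbonylation: a Stille coupling of 12 with tributyl(1-ethoxyvinyl)stannane (Pd(PPh3)4, toluene, 100 °C) would give the aryl enol ether F1, hydrolysed on work-up with 1 M HCl to the ortho-hydroxyacetophenone F2. The hydroxyl that is not hydrogen-bonded to the ketone is then benzylated selectively (BnBr, K2CO3, acetone) to give the bis(benzyloxy) hydroxyacetophenone F3. Claisen–Schmidt condensation with aldehyde 13 (KOH, EtOH–THF) gives the 2'-hydroxychalcone F4. Oxidative cyclisation (I2 cat., DMSO, 120 °C) closes ring C and rejoins the route at 19, so step 10 is no longer needed.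

Step 6. Facial selectivity may be poor or turnover slow, because the alkene carries a 2,6-disubstituted ring that is twisted out of conjugation. Fallback, from 10 to 11 by resolution: hydrogenation with the achiral catalyst [Ir(cod)(PCy3)(py)]PF6 (H2, CH2Cl2) would give the racemic diarylethane F5. This is resolved by preparative chromatography on a chiral stationary phase (amylose tris(3,5-dimethylphenylcarbamate), supercritical CO2/MeOH), and the R enantiomer is 11.

Step 11. The dioxirane may oxidise the doubly benzylic C–H or the electron-rich rings faster than the electron-poor C2=C3 bond. Fallback, from 19 to 21 without an electrophilic oxidant on the intact flavone: deprotonation at C3 with LiN(i-Pr)2 (THF, −78 °C) gives the 3-lithioflavone F6. This is trapped with B(OMe)3 as the dimethyl boronate F7 and oxidised in the same flask with H2O2/AcOH to give 21.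

**Further compounds**

F1 | step 9 | 5-(benzyloxy)-2-{(1R)-1-[4-(benzyloxy)-3,5-dimethoxyphenyl]ethyl}-4-(1-ethoxyethenyl)benzene-1,3-diol | CCOC(=C)c1c(OCc2ccccc2)cc(O)c([C@H](C)c2cc(OC)c(OCc3ccccc3)c(OC)c2)c1O
F2 | step 9 | 1-{6-(benzyloxy)-3-[(1R)-1-[4-(benzyloxy)-3,5-dimethoxyphenyl]ethyl]-2,4-dihydroxyphenyl}ethan-1-one | CC(=O)c1c(OCc2ccccc2)cc(O)c([C@H](C)c2cc(OC)c(OCc3ccccc3)c(OC)c2)c1O
F3 | step 9 | 1-{4,6-bis(benzyloxy)-3-[(1R)-1-[4-(benzyloxy)-3,5-dimethoxyphenyl]ethyl]-2-hydroxyphenyl}ethan-1-one | CC(=O)c1c(OCc2ccccc2)cc(OCc2ccccc2)c([C@H](C)c2cc(OC)c(OCc3ccccc3)c(OC)c2)c1O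
F4 | step 9 | (2E)-1-{4,6-bis(benzyloxy)-3-[(1R)-1-[4-(benzyloxy)-3,5-dimethoxyphenyl]ethyl]-2-hydroxyphenyl}-3-[4-(benzyloxy)-3-methoxyphenyl]prop-2-en-1-one | O=C(/C=C/c1ccc(OCc2ccccc2)c(OC)c1)c1c(OCc2ccccc2)cc(OCc2ccccc2)c([C@H](C)c2cc(OC)c(OCc3ccccc3)c(OC)c2)c1O
F5 | step 6 | rac-5-(benzyloxy)-2-{1-[4-(benzyloxy)-3,5-dimethoxyphenyl]ethyl}benzene-1,3-diol | Oc1cc(OCc2ccccc2)cc(O)c1C(C)c1cc(OC)c(OCc2ccccc2)c(OC)c1
F6 | step 11 | 3-lithio derivative of 19 | COc1cc(-c2oc3c([C@H](C)c4cc(OC)c(OCc5ccccc5)c(OC)c4)c(OCc4ccccc4)cc(OCc4ccccc4)c3c(=O)c2[Li])ccc1OCc1ccccc1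
F7 | step 11 | dimethyl {5,7-bis(benzyloxy)-2-[4-(benzyloxy)-3-methoxyphenyl]-8-[(1R)-1-[4-(benzyloxy)-3,5-dimethoxyphenyl]ethyl]-4-oxo-4H-chromen-3-yl}boronate | COc1cc(-c2oc3c([C@H](C)c4cc(OC)c(OCc5ccccc5)c(OC)c4)c(OCc4ccccc4)cc(OCc4ccccc4)c3c(=O)c2B(OC)OC)ccc1OCc1ccccc1
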